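**Assumption:** (R)-(+)-citronellal of ≥97% ee is used. Centres that are destroyed later (C2 of 17, 18, 20, 21; C4 of 19; C3 of 23, 24) are carried as epimer mixtures and left undefined in the SMILES.

## Retrosynthetic overview

1. Acid 33 ⇐ methyl ester 32. The (9E,11E)-phenyldiene ⇐ Horner–Wadsworth–Emmons reaction of aldehyde 29 with cinnamylphosphonate 30, placed last so the diene never meets the Lewis-acid and peroxide-forming steps.
2. C3–CH2CO2Me bond ⇐ TiCl4-mediated Mukaiyama aldol-type union of ketene silyl acetal 25 with the peroxycarbenium ion from 3-methoxy-1,2-dioxolane 24 (sets C3; epimers separated).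
3. The 1,2-dioxolane (the only ring built and kept) ⇐ ring closure of a 4-hydroperoxy-2-ketone. The tertiary C5–OO bond ⇐ invertive H2O2 opening of oxetane 19, a temporary ring made and opened before the dioxolane forms.
4. Oxetane ⇐ 1,3-diol ⇐ Ti(OiPr)4/L-(+)-tartrate epoxidation and hydride opening of (E)-allylic alcohol 13 ⇐ Cp2ZrCl2-catalysed carboalumination of alkyne 11.
5. Alkyne 11 with the (R)-methyl centre ⇐ (R)-citronellal 1 (chiral pool) plus a four-carbon Grignard reagent from 4-chlorobutan-1-ol 6.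

## Route

Step 1
Reactants: 1 (R)-(+)-citronellal
Product: 2 2-[(2R)-2,6-dimethylhept-5-en-1-yl]-1,3-dioxolane
Conditions: ethylene glycol, PPTS (cat.), benzene, reflux (Dean–Stark)
Reagents that add atoms: ethane-1,2-diol, OCCO
Why: Acid-catalysed acetalisation with azeotropic water removal masks the aldehyde for the ozonolysis and Grignard steps, the mild pyridinium catalyst suppresses the carbonyl-ene cyclisation of citronellal, and the (R) methyl centre from the chiral pool is untouched.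

Step 2
Reactants: 2 2-[(2R)-2,6-dimethylhept-5-en-1-yl]-1,3-dioxolane
Product: 4 (4R)-5-(1,3-dioxolan-2-yl)-4-methylpentan-1-ol, via aldehyde 3 (not isolated)
Conditions: O3, CH2Cl2/MeOH, −78 °C (Sudan Red 7B end-point); then NaBH4, −78 °C → rt
Reagents that add atoms: ozone, [O-][O+]=O
Why: Ozonolysis of the electron-rich trisubstituted alkene (stopped at the dye end-point so the acetal C–H is not oxidised) followed by in-situ NaBH4 reduction gives the primary alcohol directly.

Step 3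
Reactants: 4 (4R)-5-(1,3-dioxolan-2-yl)-4-methylpentan-1-ol
Product: 5 (4R)-5-(1,3-dioxolan-2-yl)-4-methylpentyl 4-methylbenzenesulfonate
Conditions: TsCl, pyridine, CH2Cl2, 0 °C → rt
Reagents that add atoms: 4-methylbenzenesulfonyl chloride, Cc1ccc(cc1)S(Cl)(=O)=O
Why: Sulfonylation of the unhindered primary alcohol gives a good leaving group for the sp3–sp3 coupling, and the acetal is safe under basic conditions.

Step 4
Reactants: 6 4-chlorobutan-1-ol
Product: 7 tert-butyl(4-chlorobutoxy)diphenylsilane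
Conditions: TBDPSCl, imidazole, CH2Cl2, 0 °C → rt
Reagents that add atoms: tert-butyl(chloro)diphenylsilane, CC(C)(C)[Si](Cl)(c1ccccc1)c1ccccc1
Why: Silylation of the primary alcohol installs the bulky, acid-robust TBDPS ether, chosen because it must survive TMSOTf, TiCl4 and acidic methanol later.

Step 5
Reactants: 5 (4R)-5-(1,3-dioxolan-2-yl)-4-methylpentyl 4-methylbenzenesulfonate; 7 tert-butyl(4-chlorobutoxy)diphenylsilane
Product: 9 tert-butyl{[(8R)-9-(1,3-dioxolan-2-yl)-8-methylnonyl]oxy}diphenylsilane, via Grignard reagent 8 (not isolated)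
Conditions: 7, Mg, THF, reflux; then 5, Li2CuCl4 (3 mol %), THF, −78 °C → rt
Reagents that add atoms: none
Why: Kochi-type Li2CuCl4-catalysed cross-coupling of a primary alkyl Grignard reagent with a primary tosylate joins the two chain halves by clean substitution without touching the remote stereocentre or the acetal.

Step 6
Reactants: 9 tert-butyl{[(8R)-9-(1,3-dioxolan-2-yl)-8-methylnonyl]oxy}diphenylsilane
Product: 10 (3R)-10-[(tert-butyldiphenylsilyl)oxy]-3-methyldecanal
Conditions: 1 M HCl, THF, rt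
Reagents that add atoms: water, O
Why: Acid-catalysed acetal hydrolysis releases the aldehyde under conditions a primary TBDPS ether tolerates.

Step 7
Reactants: 10 (3R)-10-[(tert-butyldiphenylsilyl)oxy]-3-methyldecanal
Product: 11 tert-butyl{[(8R)-8-methylundec-10-yn-1-yl]oxy}diphenylsilane
Conditions: dimethyl (1-diazo-2-oxopropyl)phosphonate, K2CO3, MeOH, 0 °C → rt
Reagents that add atoms: dimethyl (1-diazo-2-oxopropyl)phosphonate, CC(=O)C(=[N+]=[N-])P(=O)(OC)OC
Why: Ohira–Bestmann (Seyferth–Gilbert) homologation turns the aldehyde into the terminal alkyne under mild carbonate conditions, with no risk to the β-stereocentre.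

Step 8
Reactants: 11 tert-butyl{[(8R)-8-methylundec-10-yn-1-yl]oxy}diphenylsilane
Product: 13 (2E,5R)-12-[(tert-butyldiphenylsilyl)oxy]-3,5-dimethyldodec-2-en-1-ol, via alkenylalane 12 (not isolated)
Conditions: Me3Al, Cp2ZrCl2 (0.25 equiv), CH2Cl2, 0 °C → rt; then (CH2O)n, 0 °C → rt
Reagents that add atoms: trimethylaluminium, C[Al](C)C; formaldehyde (as paraformaldehyde), C=O
Why: Negishi Cp2ZrCl2-catalysed carboalumination adds Me–Al syn and regioselectively across the terminal alkyne and the alkenylalane is hydroxymethylated by formaldehyde, which fixes the (E)-trisubstituted allylic alcohol geometry.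

Step 9
Reactants: 13 (2E,5R)-12-[(tert-butyldiphenylsilyl)oxy]-3,5-dimethyldodec-2-en-1-ol
Product: 14 [(2S,3S)-3-{(2R)-9-[(tert-butyldiphenylsilyl)oxy]-2-methylnonyl}-3-methyloxiran-2-yl]methanol
Conditions: t-BuOOH, Ti(OiPr)4 (10 mol %), L-(+)-diethyl tartrate (12 mol %), 4 Å MS, CH2Cl2, −20 °C
Reagents that add atoms: tert-butyl hydroperoxide, CC(C)(C)OO
Why: Sharpless asymmetric epoxidation, in which the L-(+)-tartrate titanium complex delivers oxygen to one face of the (E)-allylic alcohol under reagent control (as for geraniol), sets the quaternary C–O centre as (3S).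

Step 10
Reactants: 14 [(2S,3S)-3-{(2R)-9-[(tert-butyldiphenylsilyl)oxy]-2-methylnonyl}-3-methyloxiran-2-yl]methanol
Product: 15 (3S,5R)-12-[(tert-butyldiphenylsilyl)oxy]-3,5-dimethyldodecane-1,3-diol
Conditions: NaAlH2(OCH2CH2OMe)2, THF, 0 °C → rt
Reagents that add atoms: none
Why: Hydroxyl-directed hydride delivery from the alkoxyaluminate to C2 of the 2,3-epoxy alcohol opens the ring away from the fully substituted carbon, giving the 1,3-diol with the tertiary C–O bond and its configuration retained.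

Step 11
Reactants: 15 (3S,5R)-12-[(tert-butyldiphenylsilyl)oxy]-3,5-dimethyldodecane-1,3-diol
Product: 16 (3S,5R)-12-[(tert-butyldiphenylsilyl)oxy]-3-hydroxy-3,5-dimethyldodecanal
Conditions: TEMPO (10 mol %), PhI(OAc)2, CH2Cl2, rt; used crude
Reagents that add atoms: none
Why: The TEMPO/PhI(OAc)2 oxoammonium oxidation is selective for the primary alcohol, cannot touch the tertiary one and stops at the aldehyde.

Step 12
Reactants: 16 (3S,5R)-12-[(tert-butyldiphenylsilyl)oxy]-3-hydroxy-3,5-dimethyldodecanal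
Product: 17 (2RS,4S,6R)-13-[(tert-butyldiphenylsilyl)oxy]-4,6-dimethyltridecane-2,4-diol
Conditions: MeMgBr (3 equiv), THF, −78 → 0 °C
Reagents that add atoms: methylmagnesium bromide, C[Mg]Br
Why: Grignard addition to the aldehyde brings in the future C3 methyl group, and the new carbinol centre forms as a mixture that does not matter because it is oxidised in step 17.

Step 13
Reactants: 17 (2RS,4S,6R)-13-[(tert-butyldiphenylsilyl)oxy]-4,6-dimethyltridecane-2,4-diol
Product: 18 (2RS,4S,6R)-13-[(tert-butyldiphenylsilyl)oxy]-4-hydroxy-4,6-dimethyltridecan-2-yl 4-methylbenzenesulfonate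
Conditions: TsCl, DMAP (cat.), pyridine, 0 °C → rt
Reagents that add atoms: 4-methylbenzenesulfonyl chloride, Cc1ccc(cc1)S(Cl)(=O)=O
Why: Sulfonylation discriminates the secondary hydroxyl from the unreactive tertiary one.

Step 14
Reactants: 18 (2RS,4S,6R)-13-[(tert-butyldiphenylsilyl)oxy]-4-hydroxy-4,6-dimethyltridecan-2-yl 4-methylbenzenesulfonate
Product: 19 (2S,4RS)-2-{(2R)-9-[(tert-butyldiphenylsilyl)oxy]-2-methylnonyl}-2,4-dimethyloxetane
Conditions: KOtBu, THF, 0 °C → rt
Reagents that add atoms: none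
Why: Intramolecular Williamson etherification (4-exo-tet) by the tertiary alkoxide closes the oxetane with the tertiary C–O bond, and so its configuration, intact.

Step 15
Reactants: 19 (2S,4RS)-2-{(2R)-9-[(tert-butyldiphenylsilyl)oxy]-2-methylnonyl}-2,4-dimethyloxetane
Product: 20 (2RS,4R,6R)-13-[(tert-butyldiphenylsilyl)oxy]-4-hydroperoxy-4,6-dimethyltridecan-2-ol
Conditions: anhydrous H2O2 in Et2O (10 equiv), TMSOTf (0.2 equiv), Et2O, −78 → 0 °C
Reagents that add atoms: hydrogen peroxide, OO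
Why: Lewis-acid-activated oxetane opening by H2O2 takes place at the more substituted carbon with inversion (borderline SN2 on the activated oxonium ion), turning the (S) tertiary ether into the (R) tertiary hydroperoxide that becomes C5.

Step 16
Reactants: 20 (2RS,4R,6R)-13-[(tert-butyldiphenylsilyl)oxy]-4-hydroperoxy-4,6-dimethyltridecan-2-ol
Product: 21 (2RS,4R,6R)-13-[(tert-butyldiphenylsilyl)oxy]-4-[(2-methoxypropan-2-yl)peroxy]-4,6-dimethyltridecan-2-ol
Conditions: 2-methoxypropene (1.1 equiv), PPTS (cat.), CH2Cl2, 0 °C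
Reagents that add atoms: 2-methoxypropene, COC(C)=C
Why: Acid-catalysed addition of the hydroperoxide, which is far more reactive than the secondary alcohol, to the enol ether protects it as a peroxyketal.

Step 17
Reactants: 21 (2RS,4R,6R)-13-[(tert-butyldiphenylsilyl)oxy]-4-[(2-methoxypropan-2-yl)peroxy]-4,6-dimethyltridecan-2-ol
Product: 22 (4R,6R)-13-[(tert-butyldiphenylsilyl)oxy]-4-[(2-methoxypropan-2-yl)peroxy]-4,6-dimethyltridecan-2-one
Conditions: Dess–Martin periodinane, pyridine, CH2Cl2, 0 °C → rt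
Reagents that add atoms: none
Why: Buffered Dess–Martin oxidation of the secondary alcohol gives the methyl ketone, leaves the peroxyketal and silyl ether intact and removes the epimeric carbinol centre.

Step 18
Reactants: 22 (4R,6R)-13-[(tert-butyldiphenylsilyl)oxy]-4-[(2-methoxypropan-2-yl)peroxy]-4,6-dimethyltridecan-2-one
Product: 24 (3RS,5R)-5-{(2R)-9-[(tert-butyldiphenylsilyl)oxy]-2-methylnonyl}-3-methoxy-3,5-dimethyl-1,2-dioxolane, via hydroxydioxolane 23 (not isolated)
Conditions: TsOH·H2O (5 mol %), MeOH, rt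
Reagents that add atoms: methanol, CO
Why: Acidic methanol cleaves the peroxyketal, the freed hydroperoxide adds to the ketone to close the 1,2-dioxolane as its peroxyhemiketal, and acid-catalysed exchange with methanol gives the methyl ketal without involving C5.

Step 19
Reactants: 24 (3RS,5R)-5-{(2R)-9-[(tert-butyldiphenylsilyl)oxy]-2-methylnonyl}-3-methoxy-3,5-dimethyl-1,2-dioxolane; 25 tert-butyl[(1-methoxyethenyl)oxy]dimethylsilane
Product: 27 methyl 2-[(3R,5R)-5-{(2R)-9-[(tert-butyldiphenylsilyl)oxy]-2-methylnonyl}-3,5-dimethyl-1,2-dioxolan-3-yl]acetate, via peroxycarbenium ion 26 (not isolated)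
Conditions: TiCl4 (1.1 equiv), 25 (2.5 equiv), CH2Cl2, −78 °C; chromatographic separation of the C3 epimers
Reagents that add atoms: none
Why: In this Mukaiyama aldol-type reaction TiCl4 ionises the methyl ketal to a planar peroxycarbenium ion that the ketene silyl acetal captures irreversibly, and because C5 (CH3 versus CH2R) gives little facial bias the C3 epimers form in roughly equal amounts and the (3R,5R)-isomer with cis ring methyls (NOE between them) is isolated by chromatography.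

Step 20
Reactants: 27 methyl 2-[(3R,5R)-5-{(2R)-9-[(tert-butyldiphenylsilyl)oxy]-2-methylnonyl}-3,5-dimethyl-1,2-dioxolan-3-yl]acetate
Product: 28 methyl 2-{(3R,5R)-5-[(2R)-9-hydroxy-2-methylnonyl]-3,5-dimethyl-1,2-dioxolan-3-yl}acetate
Conditions: HF·pyridine, THF/pyridine, 0 °C → rt
Reagents that add atoms: none
Why: Fluoride-mediated silyl ether cleavage under non-basic conditions does not affect the peroxide or the β-peroxy ester.

Step 21
Reactants: 28 methyl 2-{(3R,5R)-5-[(2R)-9-hydroxy-2-methylnonyl]-3,5-dimethyl-1,2-dioxolan-3-yl}acetate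
Product: 29 methyl 2-{(3R,5R)-3,5-dimethyl-5-[(2R)-2-methyl-9-oxononyl]-1,2-dioxolan-3-yl}acetate
Conditions: Dess–Martin periodinane, CH2Cl2, 0 °C → rt
Reagents that add atoms: none
Why: Dess–Martin oxidation stops at the aldehyde and is compatible with dialkyl peroxides.

Step 22
Reactants: 29 methyl 2-{(3R,5R)-3,5-dimethyl-5-[(2R)-2-methyl-9-oxononyl]-1,2-dioxolan-3-yl}acetate; 30 diethyl [(2E)-3-phenylprop-2-en-1-yl]phosphonate
Product: 32 methyl 2-{(3R,5R)-3,5-dimethyl-5-[(2R,9E,11E)-2-methyl-12-phenyldodeca-9,11-dien-1-yl]-1,2-dioxolan-3-yl}acetate, via lithiated phosphonate 31 (not isolated)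
Conditions: 30, LiN(SiMe3)2, THF, −78 °C; then 29, −78 → 0 °C
Reagents that add atoms: none
Why: Horner–Wadsworth–Emmons olefination with the allylic phosphonate anion forms the new C9=C10 bond with high E selectivity while the cinnamyl double bond keeps its E geometry, and at low temperature the preformed anion reacts with the aldehyde much faster than it deprotonates or attacks the ester.

Step 23
Reactants: 32 methyl 2-{(3R,5R)-3,5-dimethyl-5-[(2R,9E,11E)-2-methyl-12-phenyldodeca-9,11-dien-1-yl]-1,2-dioxolan-3-yl}acetate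
Product: 33 2-{(3R,5R)-3,5-dimethyl-5-[(2R,9E,11E)-2-methyl-12-phenyldodeca-9,11-dien-1-yl]-1,2-dioxolan-3-yl}acetic acid
Conditions: LiOH, THF/MeOH/H2O, 0 °C → rt; then 1 M HCl to pH 3
Reagents that add atoms: lithium hydroxide, [Li+].[OH-]
Why: Saponification of the methyl ester by hydroxide is faster than enolisation, so the base-sensitive β-peroxy ester and both quaternary centres survive, and mild acidification gives the free acid.

## Compound list

1 | (R)-(+)-citronellal, (3R)-3,7-dimethyloct-6-enal | C[C@H](CCC=C(C)C)CC=O | starting material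
2 | 2-[(2R)-2,6-dimethylhept-5-en-1-yl]-1,3-dioxolane | C[C@H](CCC=C(C)C)CC1OCCO1 | intermediate
3 | (4R)-5-(1,3-dioxolan-2-yl)-4-methylpentanal | C[C@H](CCC=O)CC1OCCO1 | intermediate
4 | (4R)-5-(1,3-dioxolan-2-yl)-4-methylpentan-1-ol | C[C@H](CCCO)CC1OCCO1 | intermediate
5 | (4R)-5-(1,3-dioxolan-2-yl)-4-methylpentyl 4-methylbenzenesulfonate | C[C@H](CCCOS(=O)(=O)c1ccc(C)cc1)CC1OCCO1 | intermediate
6 | 4-chlorobutan-1-ol | OCCCCCl | starting material
7 | tert-butyl(4-chlorobutoxy)diphenylsilane | ClCCCCO[Si](c1ccccc1)(c1ccccc1)C(C)(C)C | intermediate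
8 | {4-[(tert-butyldiphenylsilyl)oxy]butyl}magnesium chloride | Cl[Mg]CCCCO[Si](c1ccccc1)(c1ccccc1)C(C)(C)C | intermediate
9 | tert-butyl{[(8R)-9-(1,3-dioxolan-2-yl)-8-methylnonyl]oxy}diphenylsilane | C[C@H](CCCCCCCO[Si](c1ccccc1)(c1ccccc1)C(C)(C)C)CC1OCCO1 | intermediate
10 | (3R)-10-[(tert-butyldiphenylsilyl)oxy]-3-methyldecanal | C[C@H](CCCCCCCO[Si](c1ccccc1)(c1ccccc1)C(C)(C)C)CC=O | intermediate
11 | tert-butyl{[(8R)-8-methylundec-10-yn-1-yl]oxy}diphenylsilane | C[C@H](CCCCCCCO[Si](c1ccccc1)(c1ccccc1)C(C)(C)C)CC#C | intermediate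
12 | {(1E,4R)-11-[(tert-butyldiphenylsilyl)oxy]-2,4-dimethylundec-1-en-1-yl}dimethylalumane | C[C@H](CCCCCCCO[Si](c1ccccc1)(c1ccccc1)C(C)(C)C)C/C(C)=C/[Al](C)C | intermediate
13 | (2E,5R)-12-[(tert-butyldiphenylsilyl)oxy]-3,5-dimethyldodec-2-en-1-ol | C[C@H](CCCCCCCO[Si](c1ccccc1)(c1ccccc1)C(C)(C)C)C/C(C)=C/CO | intermediate
14 | [(2S,3S)-3-{(2R)-9-[(tert-butyldiphenylsilyl)oxy]-2-methylnonyl}-3-methyloxiran-2-yl]methanol | OC[C@@H]1O[C@@]1(C)C[C@H](C)CCCCCCCO[Si](c1ccccc1)(c1ccccc1)C(C)(C)C | intermediate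
15 | (3S,5R)-12-[(tert-butyldiphenylsilyl)oxy]-3,5-dimethyldodecane-1,3-diol | OCC[C@](O)(C)C[C@H](C)CCCCCCCO[Si](c1ccccc1)(c1ccccc1)C(C)(C)C | intermediate
16 | (3S,5R)-12-[(tert-butyldiphenylsilyl)oxy]-3-hydroxy-3,5-dimethyldodecanal | O=CC[C@](O)(C)C[C@H](C)CCCCCCCO[Si](c1ccccc1)(c1ccccc1)C(C)(C)C | intermediate
17 | (2RS,4S,6R)-13-[(tert-butyldiphenylsilyl)oxy]-4,6-dimethyltridecane-2,4-diol | CC(O)C[C@](O)(C)C[C@H](C)CCCCCCCO[Si](c1ccccc1)(c1ccccc1)C(C)(C)C | intermediate
18 | (2RS,4S,6R)-13-[(tert-butyldiphenylsilyl)oxy]-4-hydroxy-4,6-dimethyltridecan-2-yl 4-methylbenzenesulfonate | CC(OS(=O)(=O)c1ccc(C)cc1)C[C@](O)(C)C[C@H](C)CCCCCCCO[Si](c1ccccc1)(c1ccccc1)C(C)(C)C | intermediate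
19 | (2S,4RS)-2-{(2R)-9-[(tert-butyldiphenylsilyl)oxy]-2-methylnonyl}-2,4-dimethyloxetane | CC1C[C@](O1)(C)C[C@H](C)CCCCCCCO[Si](c1ccccc1)(c1ccccc1)C(C)(C)C | intermediate
20 | (2RS,4R,6R)-13-[(tert-butyldiphenylsilyl)oxy]-4-hydroperoxy-4,6-dimethyltridecan-2-ol | CC(O)C[C@@](OO)(C)C[C@H](C)CCCCCCCO[Si](c1ccccc1)(c1ccccc1)C(C)(C)C | intermediate
21 | (2RS,4R,6R)-13-[(tert-butyldiphenylsilyl)oxy]-4-[(2-methoxypropan-2-yl)peroxy]-4,6-dimethyltridecan-2-ol | CC(O)C[C@@](OOC(C)(C)OC)(C)C[C@H](C)CCCCCCCO[Si](c1ccccc1)(c1ccccc1)C(C)(C)C | intermediate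
22 | (4R,6R)-13-[(tert-butyldiphenylsilyl)oxy]-4-[(2-methoxypropan-2-yl)peroxy]-4,6-dimethyltridecan-2-one | CC(=O)C[C@@](OOC(C)(C)OC)(C)C[C@H](C)CCCCCCCO[Si](c1ccccc1)(c1ccccc1)C(C)(C)C | intermediate
23 | (3RS,5R)-5-{(2R)-9-[(tert-butyldiphenylsilyl)oxy]-2-methylnonyl}-3,5-dimethyl-1,2-dioxolan-3-ol (ring form of the 4-hydroperoxy ketone) | C[C@H](CCCCCCCO[Si](c1ccccc1)(c1ccccc1)C(C)(C)C)C[C@]1(C)CC(C)(O)OO1 | intermediate
24 | (3RS,5R)-5-{(2R)-9-[(tert-butyldiphenylsilyl)oxy]-2-methylnonyl}-3-methoxy-3,5-dimethyl-1,2-dioxolane | C[C@H](CCCCCCCO[Si](c1ccccc1)(c1ccccc1)C(C)(C)C)C[C@]1(C)CC(C)(OC)OO1 | intermediate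
25 | tert-butyl[(1-methoxyethenyl)oxy]dimethylsilane | C=C(OC)O[Si](C)(C)C(C)(C)C | starting material
26 | (5R)-5-{(2R)-9-[(tert-butyldiphenylsilyl)oxy]-2-methylnonyl}-3,5-dimethyl-4,5-dihydro-1,2-dioxol-2-ium (peroxycarbenium ion) | C[C@H](CCCCCCCO[Si](c1ccccc1)(c1ccccc1)C(C)(C)C)C[C@]1(C)CC(C)=[O+]O1 | intermediate
27 | methyl 2-[(3R,5R)-5-{(2R)-9-[(tert-butyldiphenylsilyl)oxy]-2-methylnonyl}-3,5-dimethyl-1,2-dioxolan-3-yl]acetate | C[C@H](CCCCCCCO[Si](c1ccccc1)(c1ccccc1)C(C)(C)C)C[C@]1(C)C[C@](C)(CC(=O)OC)OO1 | intermediate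
28 | methyl 2-{(3R,5R)-5-[(2R)-9-hydroxy-2-methylnonyl]-3,5-dimethyl-1,2-dioxolan-3-yl}acetate | C[C@H](CCCCCCCO)C[C@]1(C)C[C@](C)(CC(=O)OC)OO1 | intermediate
29 | methyl 2-{(3R,5R)-3,5-dimethyl-5-[(2R)-2-methyl-9-oxononyl]-1,2-dioxolan-3-yl}acetate | C[C@H](CCCCCCC=O)C[C@]1(C)C[C@](C)(CC(=O)OC)OO1 | intermediate
30 | diethyl [(2E)-3-phenylprop-2-en-1-yl]phosphonate | CCOP(=O)(OCC)C/C=C/c1ccccc1 | starting material
31 | lithium (2E)-1-(diethoxyphosphoryl)-3-phenylprop-2-en-1-ide | [Li+].CCOP(=O)(OCC)[CH-]/C=C/c1ccccc1 | intermediate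
32 | methyl 2-{(3R,5R)-3,5-dimethyl-5-[(2R,9E,11E)-2-methyl-12-phenyldodeca-9,11-dien-1-yl]-1,2-dioxolan-3-yl}acetate | C[C@H](CCCCCC/C=C/C=C/c1ccccc1)C[C@]1(C)C[C@](C)(CC(=O)OC)OO1 | intermediate
33 | 2-{(3R,5R)-3,5-dimethyl-5-[(2R,9E,11E)-2-methyl-12-phenyldodeca-9,11-dien-1-yl]-1,2-dioxolan-3-yl}acetic acid | C[C@H](CCCCCC/C=C/C=C/c1ccccc1)C[C@]1(C)C[C@](C)(CC(=O)O)OO1 | target

## Step count and risks

Total steps: 23. Longest linear sequence: 22 (steps 1–3 and 5–23; step 4 is the side branch).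

**Step 15 (oxetane opening by H2O2).** The risks are partial loss of stereospecificity through a free tertiary cation and competing elimination. Concentrated ethereal H2O2 is also a handling hazard. The fallback sets out from alkyne 11. After the same Me3Al/Cp2ZrCl2 carboalumination, alkenylalane 12 is trapped with acetaldehyde to give (3E,6R)-13-[(tert-butyldiphenylsilyl)oxy]-4,6-dimethyltridec-3-en-2-ol F1. Mukaiyama–Isayama peroxidation (bis(2,2,6,6-tetramethylheptane-3,5-dionato)cobalt as a divalent cobalt catalyst, O2, Et3SiH, ClCH2CH2Cl) places a triethylsilylperoxy group on the tertiary carbon without stereocontrol, giving (6R)-13-[(tert-butyldiphenylsilyl)oxy]-4,6-dimethyl-4-[(triethylsilyl)peroxy]tridecan-2-ol F2. Dess–Martin oxidation then gives two C4-epimeric ketones, which are diastereomers because C6 is fixed. HPLC separates (4R,6R)-13-[(tert-butyldiphenylsilyl)oxy]-4,6-dimethyl-4-[(triethylsilyl)peroxy]tridecan-2-one F3 from (4S,6R)-13-[(tert-butyldiphenylsilyl)oxy]-4,6-dimethyl-4-[(triethylsilyl)peroxy]tridecan-2-one F4. TsOH in MeOH removes the silyl group from the (4R)-ketone and closes the ring, so the route is rejoined at 24. This gives up control of C5 for a radical C–OO bond formation that has no stereospecificity to lose, and it costs half the material.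

**Step 19 (peroxycarbenium aldol).** The risk is low facial selectivity: about half the material is expected to be the unwanted C3 epimer, and the separation may need HPLC. The fallback sets out from ketone 22. A Horner–Wadsworth–Emmons reaction (trimethyl phosphonoacetate, NaH, THF) gives methyl (5R,7R)-14-[(tert-butyldiphenylsilyl)oxy]-5-[(2-methoxypropan-2-yl)peroxy]-3,5,7-trimethyltetradec-2-enoate F5 as an E/Z mixture, both isomers being usable. PPTS in MeOH frees the hydroperoxide, methyl (5R,7R)-14-[(tert-butyldiphenylsilyl)oxy]-5-hydroperoxy-3,5,7-trimethyltetradec-2-enoate F6. Et2NH in CF3CH2OH then closes the ring by 5-exo peroxy-Michael addition, rejoining the route at 27. The by-product is methyl 2-[(3S,5R)-5-{(2R)-9-[(tert-butyldiphenylsilyl)oxy]-2-methylnonyl}-3,5-dimethyl-1,2-dioxolan-3-yl]acetate F7. Because C3 is now set by a reversible C–O bond formation, this epimer can in principle be re-opened with a stronger base and recycled. The weak point is the base sensitivity of β-peroxy ketone 22 in the olefination.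

**Step 22 (olefination next to a β-peroxy ester).** The risks are ester enolisation followed by ring opening, and incomplete E selectivity at C9=C10. The fallback sets out from aldehyde 29. A Wittig reaction with the neutral stabilised ylide Ph3P=CHCHO (toluene, 60 °C) gives methyl 2-{(3R,5R)-3,5-dimethyl-5-[(2R,9E)-2-methyl-11-oxoundec-9-en-1-yl]-1,2-dioxolan-3-yl}acetate F8. A second Wittig reaction with the weakly basic ylide Ph3P=CHPh (benzyltriphenylphosphonium chloride, LiN(SiMe3)2, THF, −78 °C) gives 32 together with methyl 2-{(3R,5R)-3,5-dimethyl-5-[(2R,9E,11Z)-2-methyl-12-phenyldodeca-9,11-dien-1-yl]-1,2-dioxolan-3-yl}acetate F9. A trace of I2 in CH2Cl2 under daylight isomerises the (11Z)-diene to the favoured (9E,11E)-diene, so the route is rejoined at 32.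

## Further compounds

F1 | step 15 | (3E,6R)-13-[(tert-butyldiphenylsilyl)oxy]-4,6-dimethyltridec-3-en-2-ol | C[C@H](CCCCCCCO[Si](c1ccccc1)(c1ccccc1)C(C)(C)C)C/C(C)=C/C(C)O
F2 | step 15 | (6R)-13-[(tert-butyldiphenylsilyl)oxy]-4,6-dimethyl-4-[(triethylsilyl)peroxy]tridecan-2-ol | C[C@H](CCCCCCCO[Si](c1ccccc1)(c1ccccc1)C(C)(C)C)CC(C)(OO[Si](CC)(CC)CC)CC(C)O
F3 | step 15 | (4R,6R)-13-[(tert-butyldiphenylsilyl)oxy]-4,6-dimethyl-4-[(triethylsilyl)peroxy]tridecan-2-one | CC(=O)C[C@@](OO[Si](CC)(CC)CC)(C)C[C@H](C)CCCCCCCO[Si](c1ccccc1)(c1ccccc1)C(C)(C)C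
F4 | step 15 | (4S,6R)-13-[(tert-butyldiphenylsilyl)oxy]-4,6-dimethyl-4-[(triethylsilyl)peroxy]tridecan-2-one | CC(=O)C[C@](OO[Si](CC)(CC)CC)(C)C[C@H](C)CCCCCCCO[Si](c1ccccc1)(c1ccccc1)C(C)(C)C
F5 | step 19 | methyl (5R,7R)-14-[(tert-butyldiphenylsilyl)oxy]-5-[(2-methoxypropan-2-yl)peroxy]-3,5,7-trimethyltetradec-2-enoate | COC(=O)C=C(C)C[C@@](OOC(C)(C)OC)(C)C[C@H](C)CCCCCCCO[Si](c1ccccc1)(c1ccccc1)C(C)(C)C
F6 | step 19 | methyl (5R,7R)-14-[(tert-butyldiphenylsilyl)oxy]-5-hydroperoxy-3,5,7-trimethyltetradec-2-enoate | COC(=O)C=C(C)C[C@@](OO)(C)C[C@H](C)CCCCCCCO[Si](c1ccccc1)(c1ccccc1)C(C)(C)C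
F7 | step 19 | methyl 2-[(3S,5R)-5-{(2R)-9-[(tert-butyldiphenylsilyl)oxy]-2-methylnonyl}-3,5-dimethyl-1,2-dioxolan-3-yl]acetate | C[C@H](CCCCCCCO[Si](c1ccccc1)(c1ccccc1)C(C)(C)C)C[C@]1(C)C[C@@](C)(CC(=O)OC)OO1
F8 | step 22 | methyl 2-{(3R,5R)-3,5-dimethyl-5-[(2R,9E)-2-methyl-11-oxoundec-9-en-1-yl]-1,2-dioxolan-3-yl}acetate | C[C@H](CCCCCC/C=C/C=O)C[C@]1(C)C[C@](C)(CC(=O)OC)OO1
F9 | step 22 | methyl 2-{(3R,5R)-3,5-dimethyl-5-[(2R,9E,11Z)-2-methyl-12-phenyldodeca-9,11-dien-1-yl]-1,2-dioxolan-3-yl}acetate | C[C@H](CCCCCC/C=C/C=C\c1ccccc1)C[C@]1(C)C[C@](C)(CC(=O)OC)OO1
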